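**Strategy**

The route rests on disconnecting the C1–C2 bond of ring B. C1 is a diarylmethine para to the C4' oxygen of the pendant ring, so a free 4'-phenol makes it a latent para-quinone methide carbon. C2–C3=C4 is what an ene reaction leaves from an (E)-2-methylbut-2-enyl chain on ring A. One chiral-acid-catalysed step therefore turns a racemic para-hydroxybenzhydrol, carrying that chain ortho to the carbinol, into ring B, setting C1 and C2 (trans) and placing the C3=C4 styrene. The precursor is assembled convergently from a benzylic bromide, a stereodefined butenylboronate and silyl-protected vanillin; the only step afterwards is O-methylation.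

Key step: step 5

Numbering: naphthalene locants are used (ring A = aromatic carbons C4a–C8a; ring B = C1–C4 plus C4a and C8a); primed locants refer to the pendant aryl ring.

Assumption: the sense of induction of a given catalyst enantiomer on this substrate class cannot be assigned in advance; the enantiomer of TRIP [3,3'-bis(2,4,6-triisopropylphenyl)-1,1'-binaphthyl-2,2'-diyl hydrogen phosphate] that furnishes the (1R,2S) series, as judged from the first experiment, is the one used.

**Route**

Step 1
Reactants: 1 vanillin (4-hydroxy-3-methoxybenzaldehyde)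
Product: 2 4-[(tert-butyldimethylsilyl)oxy]-3-methoxybenzaldehyde
Conditions: TBSCl, imidazole, DMF, 0 °C → rt
Reagents that add atoms: tert-butyldimethylsilyl chloride, CC(C)(C)[Si](C)(C)Cl
Why: Silylation of the phenol under imidazole catalysis removes the acidic proton, so the aldehyde can take an aryllithium in step 3, and the aryl silyl ether can later be cleaved by fluoride without acid.

Step 2
Reactants: 3 1-bromo-2-(bromomethyl)-4,5-dimethoxybenzene (2-bromo-4,5-dimethoxybenzyl bromide); 4 2-[(Z)-but-2-en-2-yl]-4,4,5,5-tetramethyl-1,3,2-dioxaborolane (commercial; also the hydroboration product of but-2-yne with pinacolborane)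
Product: 5 1-bromo-4,5-dimethoxy-2-[(E)-2-methylbut-2-en-1-yl]benzene
Conditions: Pd(PPh3)4 (3 mol %), K2CO3, THF/H2O (10:1), 60 °C
Reagents that add atoms: none
Why: sp3–sp2 Suzuki–Miyaura coupling in which the benzylic C–Br bond undergoes oxidative addition far faster than the electron-rich, ortho-substituted aryl C–Br bond and the alkenyl group transfers with retention, so the cis-dimethyl boronate maps onto the (E)-2-methylbut-2-enyl chain (the descriptor changes from Z to E only because CH2Ar outranks CH3 whereas boron does not).

Step 3
Reactants: 5 1-bromo-4,5-dimethoxy-2-[(E)-2-methylbut-2-en-1-yl]benzene; 2 4-[(tert-butyldimethylsilyl)oxy]-3-methoxybenzaldehyde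
Product: 7 (±)-{4-[(tert-butyldimethylsilyl)oxy]-3-methoxyphenyl}{4,5-dimethoxy-2-[(E)-2-methylbut-2-en-1-yl]phenyl}methanol, via aryllithium 6 (not isolated)
Conditions: n-BuLi, THF, −78 °C; then 2, −78 → −20 °C; aq. NH4Cl
Reagents that add atoms: none
Why: Bromine–lithium exchange is fast at −78 °C and outruns deprotonation of the benzylic-allylic CH2, and 1,2-addition of the aryllithium to the non-enolisable aldehyde gives the carbinol, whose new centre needs no control because it is erased in step 5.

Step 4
Reactants: 7 (±)-{4-[(tert-butyldimethylsilyl)oxy]-3-methoxyphenyl}{4,5-dimethoxy-2-[(E)-2-methylbut-2-en-1-yl]phenyl}methanol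
Product: 8 (±)-{4,5-dimethoxy-2-[(E)-2-methylbut-2-en-1-yl]phenyl}(4-hydroxy-3-methoxyphenyl)methanol
Conditions: TBAF, AcOH, THF, 0 °C (product filtered through Et3N-deactivated silica and used at once)
Reagents that add atoms: none
Why: Fluoride-mediated desilylation of an aryl silyl ether is rapid at 0 °C, and the acetic acid buffer keeps the medium near neutral so that the freed para-hydroxybenzhydrol is neither ionised by acid nor left as a phenoxide.

Step 5
Reactants: 8 (±)-{4,5-dimethoxy-2-[(E)-2-methylbut-2-en-1-yl]phenyl}(4-hydroxy-3-methoxyphenyl)methanol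
Product: 10 4-[(1R,2S)-6,7-dimethoxy-2,3-dimethyl-1,2-dihydronaphthalen-1-yl]-2-methoxyphenol, via para-quinone methide 9 (not isolated)
Conditions: TRIP (10 mol %, the enantiomer that delivers (1R,2S)-10), 4 Å MS, toluene (0.02 M), 0 °C → rt
Reagents that add atoms: none
Why: Proposed new method: the acid ionises either enantiomer of the carbinol to the same planar para-quinone methide 9, held as a hydrogen-bonded contact ion pair with the chiral phosphate, and the tethered trisubstituted alkene adds through its CH terminus (C2) to the methide carbon C1 while the phosphate takes a benzylic C4–H from the developing tertiary C3 cation, which amounts to an intramolecular vinylogous ene reaction that restores the phenol and leaves the C3=C4 styrene. The closest known reaction types are chiral phosphoric acid-catalysed 1,6-additions of π-nucleophiles (indoles, naphthols, enamides, styrenes) to para-quinone methides generated in situ from para-hydroxybenzyl alcohols, and Brønsted acid-catalysed carbonyl-ene and cation–olefin cyclisations. Ring B closes in a 6-endo-trig mode with respect to the alkene (6-exo-trig with respect to the quinone methide C=C) through a half-chair in which C2 and C3 lie on opposite sides of the ring A plane. C1 is set by the catalyst, which shields one face of the methide carbon; C2 follows from C1 because the (E)-alkene holds its C2 methyl anti to C4 (pseudo-equatorial) while the quinone methide ring turns away from C3 and its methyl (exo), which puts aryl and methyl trans. The step needs attack through C2 and not C3, secured by the C3 methyl (tertiary versus secondary cation, six- versus five-membered ring), and proton loss from C4 and not from C2 or the C3 methyl, secured by the benzylic acidity of C4–H and conjugation of the new alkene with ring A; high dilution suppresses intermolecular arylation of 9.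

Step 6
Reactants: 10 4-[(1R,2S)-6,7-dimethoxy-2,3-dimethyl-1,2-dihydronaphthalen-1-yl]-2-methoxyphenol
Product: 11 (1R,2S)-1-(3,4-dimethoxyphenyl)-6,7-dimethoxy-2,3-dimethyl-1,2-dihydronaphthalene
Conditions: MeI, K2CO3, acetone, rt
Reagents that add atoms: iodomethane, CI
Why: Williamson O-methylation of the phenoxide, under carbonate conditions too weakly basic to deprotonate the bis-benzylic C1–H or the allylic C2–H, so both stereocentres and the styrene are untouched.

**Compound list**

1 | vanillin (4-hydroxy-3-methoxybenzaldehyde) | COc1cc(C=O)ccc1O | starting material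
2 | 4-[(tert-butyldimethylsilyl)oxy]-3-methoxybenzaldehyde | COc1cc(C=O)ccc1O[Si](C)(C)C(C)(C)C | intermediate
3 | 1-bromo-2-(bromomethyl)-4,5-dimethoxybenzene | COc1cc(Br)c(CBr)cc1OC | starting material
4 | 2-[(Z)-but-2-en-2-yl]-4,4,5,5-tetramethyl-1,3,2-dioxaborolane | C/C=C(\C)B1OC(C)(C)C(C)(C)O1 | starting material
5 | 1-bromo-4,5-dimethoxy-2-[(E)-2-methylbut-2-en-1-yl]benzene | C/C=C(\C)Cc1cc(OC)c(OC)cc1Br | intermediate
6 | {4,5-dimethoxy-2-[(E)-2-methylbut-2-en-1-yl]phenyl}lithium (not isolated) | C/C=C(\C)Cc1cc(OC)c(OC)cc1[Li] | intermediate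
7 | (±)-{4-[(tert-butyldimethylsilyl)oxy]-3-methoxyphenyl}{4,5-dimethoxy-2-[(E)-2-methylbut-2-en-1-yl]phenyl}methanol | C/C=C(\C)Cc1cc(OC)c(OC)cc1C(O)c1ccc(O[Si](C)(C)C(C)(C)C)c(OC)c1 | intermediate
8 | (±)-{4,5-dimethoxy-2-[(E)-2-methylbut-2-en-1-yl]phenyl}(4-hydroxy-3-methoxyphenyl)methanol | C/C=C(\C)Cc1cc(OC)c(OC)cc1C(O)c1ccc(O)c(OC)c1 | intermediate
9 | 4-({4,5-dimethoxy-2-[(E)-2-methylbut-2-en-1-yl]phenyl}methylidene)-2-methoxycyclohexa-2,5-dien-1-one (para-quinone methide, methide geometry undefined, not isolated) | C/C=C(\C)Cc1cc(OC)c(OC)cc1C=C2C=CC(=O)C(OC)=C2 | intermediate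
10 | 4-[(1R,2S)-6,7-dimethoxy-2,3-dimethyl-1,2-dihydronaphthalen-1-yl]-2-methoxyphenol | COc1cc([C@@H]2c3cc(OC)c(OC)cc3C=C(C)[C@H]2C)ccc1O | intermediate
11 | (1R,2S)-1-(3,4-dimethoxyphenyl)-6,7-dimethoxy-2,3-dimethyl-1,2-dihydronaphthalene | COc1ccc([C@@H]2c3cc(OC)c(OC)cc3C=C(C)[C@H]2C)cc1OC | target

**Step count**

Total step count: 6
Longest linear sequence: 5 steps (3 → 5 → 7 → 8 → 10 → 11; the branch from 1 through 2 is equally long)

**Steps most likely to fail**

1. Step 5 (Proposed new method). The catalyst may discriminate the two faces of the bound quinone methide poorly, or ring closure may be outrun by intermolecular arylation of the quinone methide. The fallback uses known chemistry and sets out from 8. An achiral Brønsted acid (p-TsOH·H2O, 10 mol %, CH2Cl2, 0.01 M, 0 °C) should effect the same ring closure as an ordinary cation–olefin cyclisation ended by proton loss, giving the racemic trans phenol (±)-4-[(1R*,2S*)-6,7-dimethoxy-2,3-dimethyl-1,2-dihydronaphthalen-1-yl]-2-methoxyphenol F1. Preparative chromatography on a chiral stationary phase (SFC, amylose tris(3,5-dimethylphenylcarbamate)) then separates the unwanted 4-[(1S,2R)-6,7-dimethoxy-2,3-dimethyl-1,2-dihydronaphthalen-1-yl]-2-methoxyphenol F2, which is set aside, from the (1R,2S)-enantiomer. That enantiomer is 10, where the route is rejoined.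

2. Step 2. Chemoselectivity may be lost through oxidative addition at the aryl C–Br bond, or the electron-rich benzylic bromide may be solvolysed by the aqueous base before it couples. The fallback inverts the polarity of the partners and sets out from 3. Zinc insertion into the benzylic C–Br bond (Zn dust, LiCl, THF, rt; aryl bromides are inert under these conditions) should give bromo[(2-bromo-4,5-dimethoxyphenyl)methyl]zinc F3. This is coupled under anhydrous Negishi conditions (Pd(PPh3)4, THF, rt) with commercial (E)-2-bromobut-2-ene (C/C=C(\C)Br), with retention at the alkenyl carbon, and the route is rejoined at 5.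

3. Step 4. The freed para-hydroxybenzhydrol may ionise prematurely to the quinone methide and oligomerise during fluoride treatment, removal of the ammonium salts or storage. The fallback unveils the carbinol last, by reduction, and sets out from 7. Oxidation (MnO2, CH2Cl2, rt) should give {4-[(tert-butyldimethylsilyl)oxy]-3-methoxyphenyl}{4,5-dimethoxy-2-[(E)-2-methylbut-2-en-1-yl]phenyl}methanone F4. Desilylation (TBAF, THF, 0 °C) should then give the storable {4,5-dimethoxy-2-[(E)-2-methylbut-2-en-1-yl]phenyl}(4-hydroxy-3-methoxyphenyl)methanone F5. Reduction with NaBH4 (MeOH/THF, 0 °C → rt), followed by a neutral extractive work-up, returns to the route at 8, which is taken directly into step 5.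

**Further compounds**

F1 | step 5 | (±)-4-[(1R*,2S*)-6,7-dimethoxy-2,3-dimethyl-1,2-dihydronaphthalen-1-yl]-2-methoxyphenol (racemate, both enantiomers written) | COc1cc([C@@H]2c3cc(OC)c(OC)cc3C=C(C)[C@H]2C)ccc1O.COc1cc([C@H]2c3cc(OC)c(OC)cc3C=C(C)[C@@H]2C)ccc1O
F2 | step 5 | 4-[(1S,2R)-6,7-dimethoxy-2,3-dimethyl-1,2-dihydronaphthalen-1-yl]-2-methoxyphenol | COc1cc([C@H]2c3cc(OC)c(OC)cc3C=C(C)[C@@H]2C)ccc1O
F3 | step 2 | bromo[(2-bromo-4,5-dimethoxyphenyl)methyl]zinc | COc1cc(Br)c(C[Zn]Br)cc1OC
F4 | step 4 | {4-[(tert-butyldimethylsilyl)oxy]-3-methoxyphenyl}{4,5-dimethoxy-2-[(E)-2-methylbut-2-en-1-yl]phenyl}methanone | C/C=C(\C)Cc1cc(OC)c(OC)cc1C(=O)c1ccc(O[Si](C)(C)C(C)(C)C)c(OC)c1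
F5 | step 4 | {4,5-dimethoxy-2-[(E)-2-methylbut-2-en-1-yl]phenyl}(4-hydroxy-3-methoxyphenyl)methanone | C/C=C(\C)Cc1cc(OC)c(OC)cc1C(=O)c1ccc(O)c(OC)c1
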